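The five-membered ring of the target (C2 = isopropenyl-bearing CH, C3 and C4 = CH2, C5 = carbinol carbon, C6 = polyene-bearing CH) is cut at C2–C3, the ring bond opposite C5. With C5 as a ketone and an alkene at C3=C4, ring C2–C6 is the 4π-closure product of a cross-conjugated divinyl ketone. One catalytic, silicon-directed Nazarov cyclisation therefore closes the ring, forms C2–C3, sets C2 (and, after equilibration, C6) and parks the alkene away from the isopropenyl group. Its precursor is a flat, achiral (1E,4E)-6-methyl-1-trimethylsilylhepta-1,4,6-trien-3-one bearing the future C7 as a silyloxymethyl group. The polyene is then attached by one Horner–Wadsworth–Emmons and one Wittig coupling.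

Key step: step 8

Assumption: the absolute sense of the cyclisation cannot be assigned in advance, so the (R) acid written in step 8 stands for whichever enantiomer of the catalyst leads to the (4S) series.
Assumption: pseudoionone is used as its (3E,5E) isomer 25, the main component of the commercial mixture, enriched by fractional distillation; phosphonate 20 (sold as an E/Z mixture, whose geometry is lost in the delocalised anion) and dialdehyde 28 are bought.

Step 1
Reactants: 1 methacrolein; 2 methyl acrylate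
Product: 3 methyl 3-hydroxy-4-methyl-2-methylidenepent-4-enoate (racemic)
Conditions: DABCO (0.2 equiv), neat (2 in excess), rt, 5–7 d
Reagents that add atoms: none
Why: Morita–Baylis–Hillman reaction, in which the DABCO–acrylate zwitterion adds to the aldehyde carbonyl of 1, and the racemic carbinol centre formed is erased in step 2.

Step 2
Reactants: 3 methyl 3-hydroxy-4-methyl-2-methylidenepent-4-enoate
Product: 5 methyl (2E)-2-(acetoxymethyl)-4-methylpenta-2,4-dienoate, via secondary acetate 4 (not isolated)
Conditions: Ac2O, Et3N, DMAP (cat.), THF, 0 °C → rt; then DABCO (0.3 equiv), 65 °C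
Reagents that add atoms: acetic anhydride, CC(=O)OC(C)=O
Why: O-Acetylation followed by the DABCO-catalysed SN2′–SN2 transposition of a Morita–Baylis–Hillman acetate, in which the amine adds to the acrylate terminus, expels acetate and is displaced again at CH2, so that the linearly conjugated (E)-dienoate with the isopropenyl group trans to the ester accumulates as the thermodynamic isomer.

Step 3
Reactants: 5 methyl (2E)-2-(acetoxymethyl)-4-methylpenta-2,4-dienoate
Product: 6 methyl (2E)-2-(hydroxymethyl)-4-methylpenta-2,4-dienoate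
Conditions: K2CO3 (0.2 equiv), MeOH, 0 °C
Reagents that add atoms: none
Why: Base-catalysed transesterification (methanolysis) removes the primary acetate as methyl acetate, exchange at the methyl ester is degenerate, and the low temperature disfavours SN2′ attack of methoxide on the allylic system.

Step 4
Reactants: 6 methyl (2E)-2-(hydroxymethyl)-4-methylpenta-2,4-dienoate
Product: 7 methyl (2E)-2-({[tert-butyl(dimethyl)silyl]oxy}methyl)-4-methylpenta-2,4-dienoate
Conditions: TBSCl, imidazole, DMF, 0 °C → rt
Reagents that add atoms: tert-butyldimethylsilyl chloride, CC(C)(C)[Si](C)(C)Cl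
Why: Standard imidazole-mediated silylation of a primary allylic alcohol gives a non-chelating ether that later leaves the ketone oxygen as the only Lewis-basic site for the catalyst.

Step 5
Reactants: 7 methyl (2E)-2-({[tert-butyl(dimethyl)silyl]oxy}methyl)-4-methylpenta-2,4-dienoate
Product: 8 (2E)-2-({[tert-butyl(dimethyl)silyl]oxy}methyl)-N-methoxy-N,4-dimethylpenta-2,4-dienamide
Conditions: MeNH(OMe)·HCl, i-PrMgCl, THF, −20 → 0 °C
Reagents that add atoms: N,O-dimethylhydroxylamine hydrochloride, CNOC.Cl
Why: Direct ester-to-Weinreb-amide conversion with the magnesium amide ClMgN(OMe)Me, which acylates at the ester carbonyl faster than it adds to the hindered α-branched dienoate and leaves the alkene geometry untouched.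

Step 6
Reactants: 9 ethynyltrimethylsilane
Product: 10 tributyl[(E)-2-(trimethylsilyl)ethenyl]stannane
Conditions: Bu3SnH, AIBN (cat.), neat, 85 °C
Reagents that add atoms: tributyltin hydride, CCCC[SnH](CCCC)CCCC
Why: Radical hydrostannylation of a terminal alkyne, in which the stannyl radical adds to the unsubstituted carbon and reversible stannyl-radical addition equilibrates the product to the (E)-alkene.

Step 7
Reactants: 8 Weinreb amide; 10 tributyl[(E)-2-(trimethylsilyl)ethenyl]stannane
Product: 12 (1E,4E)-4-({[tert-butyl(dimethyl)silyl]oxy}methyl)-6-methyl-1-(trimethylsilyl)hepta-1,4,6-trien-3-one, via (E)-2-(trimethylsilyl)vinyllithium 11 (not isolated)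
Conditions: 10, n-BuLi, THF, −78 → −40 °C; then 8, −78 °C; aq. NH4Cl, −78 °C
Reagents that add atoms: none
Why: Tin–lithium exchange proceeds with retention of alkene geometry, and addition of the vinyllithium to the Weinreb amide stops at the chelated tetrahedral intermediate, so the (1E,4E)-trienone is released only on cold quench (Weinreb ketone synthesis).

Step 8
Reactants: 12 (1E,4E)-4-({[tert-butyl(dimethyl)silyl]oxy}methyl)-6-methyl-1-(trimethylsilyl)hepta-1,4,6-trien-3-one
Product: 14 (4S,5S)-5-({[tert-butyl(dimethyl)silyl]oxy}methyl)-4-(prop-1-en-2-yl)cyclopent-2-en-1-one, via cis-enone 13 (not isolated)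
Conditions: Zn(OTf)2 (5 mol %), (R)-STRIP [SPINOL-derived phosphoric acid with 2,4,6-triisopropylphenyl groups] (6 mol %), PhOH (1.1 equiv), ClCH2CH2Cl, 40 °C; then basic Al2O3, CH2Cl2, rt
Reagents that add atoms: none
Why: Zn(OTf)2, paired with the chiral phosphate, binds the ketone oxygen of 12 and generates the 3-oxidopentadienyl cation in its U-shaped s-trans,s-trans form (favoured by the substituent on C4), which closes by conrotatory 4π electrocyclisation between C1 and C5 of the trienone; the oxyallyl cation so formed is stabilised by the β-silicon, so Me3Si is transferred to phenol, the alkene is fixed at the former C1=C2 (C2=C3 of the cyclopentenone) and the remaining zinc dienolate is protonated at the carbon bearing CH2OTBS. The closest known reaction type is the catalytic enantioselective silicon-directed Nazarov cyclisation of β-silyl divinyl ketones under a Lewis acid and a chiral Brønsted acid. One ring is closed, the five-membered carbocycle, by thermal conrotatory 4π closure of a pentadienyl cation. C4 of 14 is set by the sense of conrotation (torquoselectivity), which the chiral phosphate held at the ketone oxygen must bias, whereas C5 is expected to be set cis first, by proton delivery to the face away from the isopropenyl group (13), and is then equilibrated on basic Al2O3, by enolisation towards C5 only, to the more stable trans epimer 14. The step needs five-membered closure and one alkene position: the (4E) geometry places the isopropenyl terminus outside the U and far from C1, so that it can only stabilise the cation, and the silyl group decides which bond becomes the alkene, away from the new stereocentre.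

Step 9
Reactants: 14 (4S,5S)-5-({[tert-butyl(dimethyl)silyl]oxy}methyl)-4-(prop-1-en-2-yl)cyclopent-2-en-1-one
Product: 15 (2S,3S)-2-({[tert-butyl(dimethyl)silyl]oxy}methyl)-3-(prop-1-en-2-yl)cyclopentan-1-one
Conditions: [(Ph3P)CuH]6 (0.25 equiv), H2O (2 equiv), degassed toluene, rt
Reagents that add atoms: none
Why: Stryker conjugate reduction, in which the copper hydride adds hydride 1,4 to the enone only and the copper enolate is protonated by water, so the unactivated isopropenyl alkene, the silyl ether and both stereocentres are left untouched.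

Step 10
Reactants: 15 (2S,3S)-2-({[tert-butyl(dimethyl)silyl]oxy}methyl)-3-(prop-1-en-2-yl)cyclopentan-1-one
Product: 16 (1S,2S,3S)-2-({[tert-butyl(dimethyl)silyl]oxy}methyl)-1-methyl-3-(prop-1-en-2-yl)cyclopentan-1-ol
Conditions: MeLi, CeCl3, THF, −78 °C
Reagents that add atoms: methyllithium, [Li]C
Why: Imamoto organocerium 1,2-addition, in which the non-basic MeCeCl2 avoids enolisation and β-elimination and should attack the ketone face anti to the adjacent CH2OTBS arm, so that the new carbinol centre (1S) carries methyl trans and hydroxyl cis to that arm.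

Step 11
Reactants: 16 (1S,2S,3S)-2-({[tert-butyl(dimethyl)silyl]oxy}methyl)-1-methyl-3-(prop-1-en-2-yl)cyclopentan-1-ol
Product: 17 (1S,2S,3S)-2-(hydroxymethyl)-1-methyl-3-(prop-1-en-2-yl)cyclopentan-1-ol
Conditions: Bu4NF, THF, 0 °C → rt
Reagents that add atoms: none
Why: Fluoride-mediated cleavage of the primary tert-butyldimethylsilyl ether, to which the tertiary alcohol and the alkene are inert.

Step 12
Reactants: 17 (1S,2S,3S)-2-(hydroxymethyl)-1-methyl-3-(prop-1-en-2-yl)cyclopentan-1-ol
Product: 18 triethyl({(1S,2S,3S)-1-methyl-3-(prop-1-en-2-yl)-2-[(triethylsilyloxy)methyl]cyclopentyl}oxy)silane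
Conditions: Et3SiOTf (2.5 equiv), 2,6-lutidine, CH2Cl2, −78 → 0 °C
Reagents that add atoms: triethylsilyl trifluoromethanesulfonate, CC[Si](CC)(CC)OS(=O)(=O)C(F)(F)F
Why: Silyl triflate with 2,6-lutidine silylates both the primary and the hindered tertiary hydroxyl, which masks the tertiary alcohol so that the aldehyde of step 13 is not a free aldol prone to retro-aldol cleavage or dehydration.

Step 13
Reactants: 18 triethyl({(1S,2S,3S)-1-methyl-3-(prop-1-en-2-yl)-2-[(triethylsilyloxy)methyl]cyclopentyl}oxy)silane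
Product: 19 (1R,2S,5S)-2-methyl-5-(prop-1-en-2-yl)-2-(triethylsilyloxy)cyclopentane-1-carbaldehyde
Conditions: (COCl)2, DMSO, CH2Cl2, −78 → −30 °C; then Et3N, −78 → 0 °C
Reagents that add atoms: none
Why: Swern oxidation applied directly to a primary triethylsilyl ether, in which the chlorosulfonium salt cleaves only the unhindered primary Si–O bond and the alkoxysulfonium collapses to the aldehyde, while the tertiary silyl ether survives and the aldehyde-bearing centre is already trans to both neighbouring carbon substituents.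

Step 14
Reactants: 19 (1R,2S,5S)-2-methyl-5-(prop-1-en-2-yl)-2-(triethylsilyloxy)cyclopentane-1-carbaldehyde; 20 ethyl (2E)-4-(diethoxyphosphoryl)-3-methylbut-2-enoate (triethyl 3-methyl-4-phosphonocrotonate)
Product: 22 ethyl (2E,4E)-3-methyl-5-[(1R,2S,5S)-2-methyl-5-(prop-1-en-2-yl)-2-(triethylsilyloxy)cyclopentyl]penta-2,4-dienoate, via lithiated phosphonate 21 (not isolated)
Conditions: 20, LiN(SiMe3)2, THF, −78 °C; then 19, −78 → 0 °C
Reagents that add atoms: none
Why: Horner–Wadsworth–Emmons olefination with a vinylogous phosphonate, whose stabilised anion reacts at the carbon next to phosphorus to give the new disubstituted alkene E, while the trisubstituted alkene should emerge mainly E because the delocalised anion equilibrates before coupling.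

Step 15
Reactants: 22 ethyl (2E,4E)-3-methyl-5-[(1R,2S,5S)-2-methyl-5-(prop-1-en-2-yl)-2-(triethylsilyloxy)cyclopentyl]penta-2,4-dienoate
Product: 23 (2E,4E)-3-methyl-5-[(1R,2S,5S)-2-methyl-5-(prop-1-en-2-yl)-2-(triethylsilyloxy)cyclopentyl]penta-2,4-dien-1-ol
Conditions: i-Bu2AlH, CH2Cl2, −78 °C; aq. KNa tartrate
Reagents that add atoms: none
Why: i-Bu2AlH reduces the conjugated ester 1,2 to the allylic alcohol at low temperature without touching the diene, the isopropenyl group or the silyl ether.

Step 16
Reactants: 23 (2E,4E)-3-methyl-5-[(1R,2S,5S)-2-methyl-5-(prop-1-en-2-yl)-2-(triethylsilyloxy)cyclopentyl]penta-2,4-dien-1-ol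
Product: 24 {(2E,4E)-5-[(1R,2S,5S)-2-hydroxy-2-methyl-5-(prop-1-en-2-yl)cyclopentyl]-3-methylpenta-2,4-dien-1-yl}triphenylphosphonium bromide
Conditions: PPh3·HBr (1.2 equiv), MeOH, rt
Reagents that add atoms: triphenylphosphine hydrobromide, Br.c1ccc(cc1)P(c1ccccc1)c1ccccc1
Why: Phosphonium salt formation as used for retinoid and carotenoid C15 salts, in which the dienyl alcohol ionises to a pentadienyl cation that triphenylphosphine captures at the unhindered primary terminus, while the same acidic methanol cleaves the tertiary triethylsilyl ether that is no longer needed.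

Step 17
Reactants: 25 (3E,5E)-pseudoionone [(3E,5E)-6,10-dimethylundeca-3,5,9-trien-2-one]
Product: 26 (4E,6E)-3,7,11-trimethyldodeca-1,4,6,10-tetraen-3-ol (racemic)
Conditions: CH2=CHMgBr, THF, −20 → 0 °C; aq. NH4Cl
Reagents that add atoms: vinylmagnesium bromide, C=C[Mg]Br
Why: Grignard 1,2-addition to the dienone carbonyl at low temperature gives the tertiary carbinol, whose stereocentre is of no consequence because it is lost in step 18.

Step 18
Reactants: 26 (4E,6E)-3,7,11-trimethyldodeca-1,4,6,10-tetraen-3-ol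
Product: 27 [(2E,4E,6E)-3,7,11-trimethyldodeca-2,4,6,10-tetraen-1-yl]triphenylphosphonium bromide
Conditions: PPh3·HBr, MeOH, rt
Reagents that add atoms: triphenylphosphine hydrobromide, Br.c1ccc(cc1)P(c1ccccc1)c1ccccc1
Why: The tertiary vinyl carbinol ionises to a delocalised allyl cation that triphenylphosphine captures at the primary terminus, giving the allylically transposed phosphonium salt with an (E)-trisubstituted alkene (standard C15 Wittig salt formation of carotenoid synthesis).

Step 19
Reactants: 27 [(2E,4E,6E)-3,7,11-trimethyldodeca-2,4,6,10-tetraen-1-yl]triphenylphosphonium bromide; 28 (2E,4E,6E)-2,7-dimethylocta-2,4,6-trienedial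
Product: 30 (2E,4E,6E,8E,10E,12E,14E)-2,7,11,15,19-pentamethylicosa-2,4,6,8,10,12,14,18-octaenal, via phosphorus ylide 29 (not isolated)
Conditions: 28 (3 equiv), NaOMe, CH2Cl2–MeOH, 0 °C → rt; then I2 (cat.), CH2Cl2, rt, light
Reagents that add atoms: none
Why: Wittig reaction of the allylic ylide with an excess of the symmetrical dialdehyde should stop at mono-olefination, and iodine-catalysed equilibration converts the Z isomer of the new disubstituted alkene into the all-E polyenal.

Step 20
Reactants: 24 ring-bearing C15 phosphonium bromide; 30 C25 polyenal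
Product: 32 (1S,2R,3S)-1-methyl-2-[(1E,3E,5E,7E,9E,11E,13E,15E,17E,19E)-3,7,12,16,20,24-hexamethylpentacosa-1,3,5,7,9,11,13,15,17,19,23-undecaen-1-yl]-3-(prop-1-en-2-yl)cyclopentan-1-ol (target), via phosphorus ylide 31 (not isolated)
Conditions: NaOMe, CH2Cl2–MeOH, 0 °C → rt, dark, Ar; then n-heptane, 90 °C
Reagents that add atoms: none
Why: Wittig coupling of the C15 ylide with the C25 polyenal forms the C11=C12 bond of the C40 chain without affecting the free tertiary alcohol or the ring stereocentres, and heating in heptane should convert Z isomers into the all-E polyene.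

Compound list
1 | methacrolein | C=C(C)C=O | starting material
2 | methyl acrylate | C=CC(=O)OC | starting material
3 | methyl 3-hydroxy-4-methyl-2-methylidenepent-4-enoate (racemic) | C=C(C)C(O)C(=C)C(=O)OC | intermediate
4 | methyl 3-acetoxy-4-methyl-2-methylidenepent-4-enoate (racemic) | C=C(C)C(OC(C)=O)C(=C)C(=O)OC | intermediate
5 | methyl (2E)-2-(acetoxymethyl)-4-methylpenta-2,4-dienoate | C=C(C)/C=C(\COC(C)=O)C(=O)OC | intermediate
6 | methyl (2E)-2-(hydroxymethyl)-4-methylpenta-2,4-dienoate | C=C(C)/C=C(\CO)C(=O)OC | intermediate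
7 | methyl (2E)-2-({[tert-butyl(dimethyl)silyl]oxy}methyl)-4-methylpenta-2,4-dienoate | C=C(C)/C=C(\CO[Si](C)(C)C(C)(C)C)C(=O)OC | intermediate
8 | (2E)-2-({[tert-butyl(dimethyl)silyl]oxy}methyl)-N-methoxy-N,4-dimethylpenta-2,4-dienamide | C=C(C)/C=C(\CO[Si](C)(C)C(C)(C)C)C(=O)N(C)OC | intermediate
9 | ethynyltrimethylsilane | C#C[Si](C)(C)C | starting material
10 | tributyl[(E)-2-(trimethylsilyl)ethenyl]stannane | CCCC[Sn](CCCC)(CCCC)/C=C/[Si](C)(C)C | intermediate
11 | (E)-2-(trimethylsilyl)vinyllithium | [Li]/C=C/[Si](C)(C)C | intermediate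
12 | (1E,4E)-4-({[tert-butyl(dimethyl)silyl]oxy}methyl)-6-methyl-1-(trimethylsilyl)hepta-1,4,6-trien-3-one | C[Si](C)(C)/C=C/C(=O)/C(CO[Si](C)(C)C(C)(C)C)=C/C(C)=C | intermediate
13 | (4S,5R)-5-({[tert-butyl(dimethyl)silyl]oxy}methyl)-4-(prop-1-en-2-yl)cyclopent-2-en-1-one (cis epimer) | C=C(C)[C@H]1C=CC(=O)[C@H]1CO[Si](C)(C)C(C)(C)C | intermediate
14 | (4S,5S)-5-({[tert-butyl(dimethyl)silyl]oxy}methyl)-4-(prop-1-en-2-yl)cyclopent-2-en-1-one | C=C(C)[C@H]1C=CC(=O)[C@@H]1CO[Si](C)(C)C(C)(C)C | intermediate
15 | (2S,3S)-2-({[tert-butyl(dimethyl)silyl]oxy}methyl)-3-(prop-1-en-2-yl)cyclopentan-1-one | C=C(C)[C@H]1CCC(=O)[C@@H]1CO[Si](C)(C)C(C)(C)C | intermediate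
16 | (1S,2S,3S)-2-({[tert-butyl(dimethyl)silyl]oxy}methyl)-1-methyl-3-(prop-1-en-2-yl)cyclopentan-1-ol | C=C(C)[C@H]1CC[C@](C)(O)[C@@H]1CO[Si](C)(C)C(C)(C)C | intermediate
17 | (1S,2S,3S)-2-(hydroxymethyl)-1-methyl-3-(prop-1-en-2-yl)cyclopentan-1-ol | C=C(C)[C@H]1CC[C@](C)(O)[C@@H]1CO | intermediate
18 | triethyl({(1S,2S,3S)-1-methyl-3-(prop-1-en-2-yl)-2-[(triethylsilyloxy)methyl]cyclopentyl}oxy)silane | C=C(C)[C@H]1CC[C@](C)(O[Si](CC)(CC)CC)[C@@H]1CO[Si](CC)(CC)CC | intermediate
19 | (1R,2S,5S)-2-methyl-5-(prop-1-en-2-yl)-2-(triethylsilyloxy)cyclopentane-1-carbaldehyde | C=C(C)[C@H]1CC[C@](C)(O[Si](CC)(CC)CC)[C@@H]1C=O | intermediate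
20 | ethyl (2E)-4-(diethoxyphosphoryl)-3-methylbut-2-enoate | CCOC(=O)/C=C(\C)CP(=O)(OCC)OCC | starting material
21 | lithium salt of 20, deprotonated at the carbon next to phosphorus | CCOC(=O)/C=C(\C)[CH-]P(=O)(OCC)OCC.[Li+] | intermediate
22 | ethyl (2E,4E)-3-methyl-5-[(1R,2S,5S)-2-methyl-5-(prop-1-en-2-yl)-2-(triethylsilyloxy)cyclopentyl]penta-2,4-dienoate | C=C(C)[C@H]1CC[C@](C)(O[Si](CC)(CC)CC)[C@@H]1/C=C/C(C)=C/C(=O)OCC | intermediate
23 | (2E,4E)-3-methyl-5-[(1R,2S,5S)-2-methyl-5-(prop-1-en-2-yl)-2-(triethylsilyloxy)cyclopentyl]penta-2,4-dien-1-ol | C=C(C)[C@H]1CC[C@](C)(O[Si](CC)(CC)CC)[C@@H]1/C=C/C(C)=C/CO | intermediate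
24 | {(2E,4E)-5-[(1R,2S,5S)-2-hydroxy-2-methyl-5-(prop-1-en-2-yl)cyclopentyl]-3-methylpenta-2,4-dien-1-yl}triphenylphosphonium bromide | C=C(C)[C@H]1CC[C@](C)(O)[C@@H]1/C=C/C(C)=C/C[P+](c1ccccc1)(c1ccccc1)c1ccccc1.[Br-] | intermediate
25 | (3E,5E)-pseudoionone, (3E,5E)-6,10-dimethylundeca-3,5,9-trien-2-one | CC(=O)/C=C/C=C(\C)CCC=C(C)C | starting material
26 | (4E,6E)-3,7,11-trimethyldodeca-1,4,6,10-tetraen-3-ol (racemic) | C=CC(C)(O)/C=C/C=C(\C)CCC=C(C)C | intermediate
27 | [(2E,4E,6E)-3,7,11-trimethyldodeca-2,4,6,10-tetraen-1-yl]triphenylphosphonium bromide | CC(C)=CCC/C(C)=C/C=C/C(C)=C/C[P+](c1ccccc1)(c1ccccc1)c1ccccc1.[Br-] | intermediate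
28 | (2E,4E,6E)-2,7-dimethylocta-2,4,6-trienedial | O=C/C(C)=C/C=C/C=C(C)/C=O | starting material
29 | ylide of 27, [(2E,4E,6E)-3,7,11-trimethyldodeca-2,4,6,10-tetraen-1-ylidene]triphenylphosphorane | CC(C)=CCC/C(C)=C/C=C/C(C)=C/C=P(c1ccccc1)(c1ccccc1)c1ccccc1 | intermediate
30 | (2E,4E,6E,8E,10E,12E,14E)-2,7,11,15,19-pentamethylicosa-2,4,6,8,10,12,14,18-octaenal | O=C/C(C)=C/C=C/C=C(C)/C=C/C=C(C)/C=C/C=C(\C)CCC=C(C)C | intermediate
31 | ylide of 24, {(2E,4E)-5-[(1R,2S,5S)-2-hydroxy-2-methyl-5-(prop-1-en-2-yl)cyclopentyl]-3-methylpenta-2,4-dien-1-ylidene}triphenylphosphorane | C=C(C)[C@H]1CC[C@](C)(O)[C@@H]1/C=C/C(C)=C/C=P(c1ccccc1)(c1ccccc1)c1ccccc1 | intermediate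
32 | (1S,2R,3S)-1-methyl-2-[(1E,3E,5E,7E,9E,11E,13E,15E,17E,19E)-3,7,12,16,20,24-hexamethylpentacosa-1,3,5,7,9,11,13,15,17,19,23-undecaen-1-yl]-3-(prop-1-en-2-yl)cyclopentan-1-ol | C=C(C)[C@H]1CC[C@](C)(O)[C@@H]1/C=C/C(C)=C/C=C/C(C)=C/C=C/C=C(C)/C=C/C=C(C)/C=C/C=C(\C)CCC=C(C)C | target

Total step count: 20. Longest linear sequence: 16 steps (steps 1–5, 7–16 and 20).

Steps most likely to fail

1. Step 8. The extra conjugation into the isopropenyl arm may slow the electrocyclisation and open the way to oligomerisation or capture of the cation by phenol. The chiral phosphate may also bias the sense of conrotation too weakly, and the alumina equilibration may stop short of the trans epimer. Fallback: setting out from 12, stoichiometric FeCl3 in CH2Cl2 at −40 °C (the classical, racemic silicon-directed Nazarov cyclisation) followed by basic Al2O3 would give the racemic trans-enone F1. Conjugate reduction, methyl addition and desilylation as in steps 9–11 would then lead through the racemic ketone F2 and the racemic silyl carbinol F3 to the racemic diol F4. Acylation of the primary hydroxyl with (1S)-(−)-camphanic chloride (pyridine, DMAP) would give the camphanate of the (1S,2S,3S) diol F5 and the camphanate of the antipodal diol F6, to be separated by crystallisation or chromatography. Methanolysis of F5 (K2CO3, MeOH) comes back to the route at 17.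

2. Step 10. Facial selectivity may be poor, because methyl must arrive on the ring face that also carries the isopropenyl group, which opposes the shielding by the adjacent CH2OTBS arm. Fallback: setting out from 15, non-basic carbonyl methylenation with Cp2TiMe2 (toluene, 65 °C) would give the exocyclic alkene F7, and Bu4NF the homoallylic alcohol F8. Hydroxyl-directed epoxidation with VO(acac)2 and t-BuOOH delivers oxygen to the face of the CH2OH arm and would give the spiro-epoxide F9. Opening with LiAlH4 at the epoxide CH2 leaves the tertiary hydroxyl cis to that arm and comes back to the route at 17.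

3. Step 14. The strongly basic phosphonate anion may trigger β-elimination of silanolate from, or epimerisation of, the α-branched aldehyde, and the trisubstituted alkene may form as an E/Z mixture. Fallback: setting out from 19, a neutral Wittig reaction with the stabilised ylide Ph3P=CHC(O)CH3 (toluene, 80 °C) would give the (E)-enone F10 without exposing the aldehyde to a strong base. Horner–Wadsworth–Emmons reaction of this methyl ketone with triethyl phosphonoacetate (NaH, THF), followed by separation of the minor Z isomer, comes back to the route at 22.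

Further compounds
F1 | step 8 | racemic trans-5-({[tert-butyl(dimethyl)silyl]oxy}methyl)-4-(prop-1-en-2-yl)cyclopent-2-en-1-one | C=C(C)[C@H]1C=CC(=O)[C@@H]1CO[Si](C)(C)C(C)(C)C.C=C(C)[C@@H]1C=CC(=O)[C@H]1CO[Si](C)(C)C(C)(C)C
F2 | step 8 | racemic trans-2-({[tert-butyl(dimethyl)silyl]oxy}methyl)-3-(prop-1-en-2-yl)cyclopentan-1-one | C=C(C)[C@H]1CCC(=O)[C@@H]1CO[Si](C)(C)C(C)(C)C.C=C(C)[C@@H]1CCC(=O)[C@H]1CO[Si](C)(C)C(C)(C)C
F3 | step 8 | racemic 16, rac-(1S,2S,3S)-2-({[tert-butyl(dimethyl)silyl]oxy}methyl)-1-methyl-3-(prop-1-en-2-yl)cyclopentan-1-ol | C=C(C)[C@H]1CC[C@](C)(O)[C@@H]1CO[Si](C)(C)C(C)(C)C.C=C(C)[C@@H]1CC[C@@](C)(O)[C@H]1CO[Si](C)(C)C(C)(C)C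
F4 | step 8 | racemic 17, rac-(1S,2S,3S)-2-(hydroxymethyl)-1-methyl-3-(prop-1-en-2-yl)cyclopentan-1-ol | C=C(C)[C@H]1CC[C@](C)(O)[C@@H]1CO.C=C(C)[C@@H]1CC[C@@](C)(O)[C@H]1CO
F5 | step 8 | [(1S,2S,5S)-2-hydroxy-2-methyl-5-(prop-1-en-2-yl)cyclopentyl]methyl (1S,4R)-4,7,7-trimethyl-3-oxo-2-oxabicyclo[2.2.1]heptane-1-carboxylate | C=C(C)[C@H]1CC[C@](C)(O)[C@@H]1COC(=O)[C@@]23CC[C@@](C)(C(=O)O2)C3(C)C
F6 | step 8 | [(1R,2R,5R)-2-hydroxy-2-methyl-5-(prop-1-en-2-yl)cyclopentyl]methyl (1S,4R)-4,7,7-trimethyl-3-oxo-2-oxabicyclo[2.2.1]heptane-1-carboxylate | C=C(C)[C@@H]1CC[C@@](C)(O)[C@H]1COC(=O)[C@@]23CC[C@@](C)(C(=O)O2)C3(C)C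
F7 | step 10 | tert-butyl(dimethyl){[(1R,5S)-2-methylidene-5-(prop-1-en-2-yl)cyclopentyl]methoxy}silane | C=C(C)[C@H]1CCC(=C)[C@@H]1CO[Si](C)(C)C(C)(C)C
F8 | step 10 | [(1R,5S)-2-methylidene-5-(prop-1-en-2-yl)cyclopentyl]methanol | C=C(C)[C@H]1CCC(=C)[C@@H]1CO
F9 | step 10 | [(3S,4S,5S)-5-(prop-1-en-2-yl)-1-oxaspiro[2.4]heptan-4-yl]methanol | C=C(C)[C@H]1CC[C@@]2(CO2)[C@@H]1CO
F10 | step 14 | (3E)-4-[(1R,2S,5S)-2-methyl-5-(prop-1-en-2-yl)-2-(triethylsilyloxy)cyclopentyl]but-3-en-2-one | C=C(C)[C@H]1CC[C@](C)(O[Si](CC)(CC)CC)[C@@H]1/C=C/C(C)=O
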